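| flask | starting material | partner | free catalyst | remark |
|---|---|---|---|---|
| cedar | 0.50 M | 2 M | 2 mM | run made earlier |
| flask | 1.0 M | 2.00 M | 2.0 mM |  |

cedar run (percent of the starting material charged)

| time / s | target / % | starting material / % |
|---|---|---|
| 10.0 | 52.1 | 47.6 |
| 12.0 | 56.2 | 42.3 |
| 15.0 | 65.3 | 35.1 |
| 25.0 | 80.7 | 20.8 |
| 40.0 | 90.6 | 10.4 |
| 60.0 | 94.8 | 5.2 |
| 90.0 | 97.2 | 2.8 |

(each reading ± 0.5 percentage points)

1. apparent order in partner when 50% of the starting material are converted (percent change of the rate of making target for one percent more partner charged)

- what was read earlier has a scatter of 0.5 percentage points, one standard deviation
- on the list of suspects stand: free catalyst -> spent catalyst; 2 free catalyst <-> resting dimer; starting material + partner + free catalyst -> free catalyst + target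
- no earlier run changes the charge of partner; that part of a forecast is a guess

In the flask, 50% conversion of the starting material takes 0.500 M of partner out of the 2.00 M charged, if the suspect step uses one of each. The bench rule for a partner in excess is to freeze c(partner), call the step pseudo-first-order and expect order one. At 50% conversion the cedar run has spent 12.5% of its partner, so the rule is tolerable there. The flask has spent a quarter, so the rule stops working there.

In the flask, the amount used up at that conversion stays the same when more partner is charged, so one percent more charge raises c(partner) there by more than one percent. The lever, c(partner) charged over c(partner) present at the conversion looked at, is 1.33 in the flask. With the catalyst frozen and first order in partner guessed, this is the order at fixed conversion.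

The catalyst may not stay constant either. In the cedar run, starting material falls from 20.8% to 10.4% in 15.0 s, but the next halving, to 5.2%, takes 20.0 s. My own reckoning stands at the lever, with a catalyst term left open.

The forecast gives 1.46, range 1.36 to 1.56, starting from “the direct term, assuming first order in partner” and adding 0.12 for the catalyst.

The flask gives 1.5, inside that range, and reaches 50% conversion at 0.171 min.

    free catalyst → spent catalyst (k = 0.0860 s⁻¹)
    2 free catalyst ⇌ resting dimer, settled at all times (K = 5700 L mol⁻¹)
    starting material + partner + free catalyst → free catalyst + target (k = 110 L² mol⁻² s⁻¹)

That order stands 0.170 above the flask's lever of 1.33. The cedar run has passed 50% conversion at its first reading, with 47.6% of the starting material left at 10.0 s, and its lever at 50% conversion is 1.14.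

The runs were computed from invented constants, noise included.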